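## The problem

- Target **13** is an achiral bibenzyl. Ring A is numbered from the ester carbon: C1 CO2Me, C2 OH, C3 prenyl, C4 OH, C5 prenyl, C6 the CH2CH2 link to ring B (4-hydroxyphenyl).
- There is no stereocentre. The whole difficulty is connectivity: a benzene ring with six contiguous, mutually different substituents, for which no simple aromatic building block exists.
- Both C-prenyl groups sit ortho to free phenols. Such o-prenylphenols close to chromans under acid and to chromenes or cyclic halo-ethers under DDQ, halonium sources or divalent palladium.
- C-prenylation of a resorcinol competes with O-prenylation, so late introduction of the prenyl groups is unattractive.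
- Ring B carries a third phenol that is more nucleophilic than the hydrogen-bonded ring A phenols and has to be masked by a group removable without acid or hydrogen.
- The feature that opens the plan: C3, C4 and C5 of ring A, with the C4 oxygen and the two prenyl groups, are symmetric about C4. They are the skeleton of the symmetric ketone **3**, whose two α-carbons are C3 and C5.
- C1 and C2 with the ester are the two carbons of a malonate (**7**), and C6 with its side chain is an aldehyde carbon (**6**). Since a resorcinol is the dehydro form of a cyclohexane-1,3-dione, ring A can be built from these three open-chain pieces one oxidation level below the arene, where the prenyl groups only watch enolate chemistry.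

## Retrosynthesis

**13 ⇒ 12.** The O–allyl bond on ring B is the only protecting-group bond. Allyl is chosen over silyl (lost in methoxide), benzyl (hydrogenolysis would reduce the prenyl groups) and acetal groups (acid would close chromans). The forward step must free one phenol under neutral conditions.

**12 ⇒ 10.** The C1=C6 unsaturation of the arene is removed, giving the 2,4-dioxocyclohexanecarboxylate **10**. Working at this level takes the o-prenylphenols out of the route until the last two steps. The forward step must take two hydrogens (C1–H, C6–H) without acid, halonium or quinone oxidants. This is done through the C1 selenide **11**, which can only eliminate towards C6.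

**10 ⇒ 3 + 8 (key cut).** The C5–C6 bond (Michael) and the C2–C3 bond (Dieckmann) are cut, through the open-chain adduct **9**.
- Symmetric **3** has only one enolate, so no regiochemistry arises.
- **8** is an unhindered, doubly activated acceptor.
- Only one six-membered closure is possible from **9**.
- The neighbouring pair of cuts (C1–C6 and C2–C3, malonate **7** onto a condensation product of **3** and **6**) reaches the same **9** but needs two more operations; it is kept as the fallback.
- The precursors are two acyclic compounds of 13 and 17 carbons; the product holds all six ring carbons and all six substituents of ring A.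

**8 ⇒ 6 + 7; 6 ⇒ 5 ⇒ 4.** The C1=C6 alkene of **8** is a Knoevenagel bond between aldehyde **6** and dimethyl malonate **7**. Aldehyde **6** comes from commercial 3-(4-hydroxyphenyl)propan-1-ol **4** by phenol allylation (**5**) and alcohol oxidation.

**3 ⇒ 1 + 2.** The C7–C8 bond of **3** is cut to the kinetic enolate of commercial 6-methylhept-5-en-2-one **1** and prenyl bromide **2**. One alkylation turns a commodity ketone, which already holds one prenyl arm, into the symmetric ketone.

## Roads not taken

**Alternative 1:** the obvious route. Cut both aryl–prenyl bonds and prenylate methyl 2,4-dihydroxy-6-[2-(4-hydroxyphenyl)ethyl]benzoate **A1** twice with **2** and base, or with a prenyl cation source.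
- The ambident resorcinolate gives O- as well as C-alkylation, and mono-, di- and over-alkylated products together.
- Ring B would need protection anyway.
- Cationic conditions close chromans as soon as the first prenyl group is on.
- **A1** is itself several steps from commercial arenes, so the hard part of the ring is made unselectively at the end. In the chosen plan the prenyl groups are placed by construction.

**Alternative 2:** a Danheiser benzannulation. Thermal opening of cyclobutenone **A2** gives a vinylketene; [2+2] addition to siloxyalkyne **A3**, 4π-opening and 6π-closure would give the silyl-protected arene **A4** with the correct pattern.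
- The ring construction is regiospecific, but **A2** (a four-membered ring with three different substituents and an ester) is not much simpler than ring A and needs its own multistep, regiochemically uncertain synthesis.
- **A3** has to be made from a prenylated ynolate.
- The hot vinylketenes carry prenyl alkenes that can be trapped intramolecularly.
- The route would be longer than seven steps.

**Alternative 3:** the same three pieces joined at the arene oxidation level. The enolate of **3** would add to chloroalkylidene malonate **A5** with loss of chloride, and the keto alkylidene malonate **A6** would be expected to close to **12** directly.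
- **A5** is tetrasubstituted, so the new bond would join a tertiary enolate carbon to a fully substituted alkene carbon, and proton transfer from its γ-CH2 would compete.
- In **A6** the most acidic hydrogen is C5–H; the resulting delocalised anion deactivates both esters towards the C3 enolate.
- The enol oxygen of **A6** lies six atoms from the cis ester, and lactonisation to the 2-pyranone **A7** is the usual fate of such intermediates.
- The dihydro level avoids all three problems at the cost of one dehydrogenation.

Key step: step 5

Assumption: intermediates **9**, **10** and **11** are carried as mixtures of diastereomers (**10** also as keto–enol tautomers). This has no consequence, because all their stereocentres become sp2 carbons in step 6.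

## Steps

Step 1
Reactants: 1 6-methylhept-5-en-2-one; 2 1-bromo-3-methylbut-2-ene (prenyl bromide)
Product: 3 2,10-dimethylundeca-2,9-dien-6-one
Conditions: LiN(i-Pr)2 (1.05 equiv), THF, −78 °C; then 2, DMPU, −78 → 0 °C
Reagents that add atoms: none
Why: Kinetic deprotonation of the methyl ketone at −78 °C takes a CH3 proton; the terminal lithium enolate is alkylated (SN2) by the reactive allylic bromide before it can equilibrate, which adds the second prenyl arm and makes the ketone symmetric.

Step 2
Reactants: 4 3-(4-hydroxyphenyl)propan-1-ol
Product: 5 3-[4-(prop-2-en-1-yloxy)phenyl]propan-1-ol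
Conditions: allyl bromide, K2CO3, acetone, reflux
Reagents that add atoms: allyl bromide, C=CCBr
Why: Williamson ether synthesis; K2CO3 deprotonates only the phenol, so the primary alcohol stays free, and the allyl ether should survive every later base and leave under neutral conditions.

Step 3
Reactants: 5 3-[4-(prop-2-en-1-yloxy)phenyl]propan-1-ol
Product: 6 3-[4-(prop-2-en-1-yloxy)phenyl]propanal
Conditions: TEMPO (10 mol %), PhI(OAc)2, CH2Cl2, rt
Reagents that add atoms: none
Why: Oxoammonium-mediated oxidation of a primary alcohol stops at the aldehyde and should touch neither the allyl ether nor the arene.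

Step 4
Reactants: 6 3-[4-(prop-2-en-1-yloxy)phenyl]propanal; 7 dimethyl propanedioate (dimethyl malonate)
Product: 8 dimethyl 2-{3-[4-(prop-2-en-1-yloxy)phenyl]propylidene}propanedioate
Conditions: piperidine (cat.), AcOH (cat.), 4 Å MS, CH2Cl2, rt
Reagents that add atoms: none
Why: Knoevenagel condensation through the iminium ion with removal of water; the two esters are identical, so no alkene geometry arises, and room temperature limits self-aldol reaction and deconjugation of the enolisable aldehyde.

Step 5
Reactants: 3 2,10-dimethylundeca-2,9-dien-6-one; 8 dimethyl 2-{3-[4-(prop-2-en-1-yloxy)phenyl]propylidene}propanedioate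
Product: 10 methyl 3,5-bis(3-methylbut-2-en-1-yl)-2,4-dioxo-6-{2-[4-(prop-2-en-1-yloxy)phenyl]ethyl}cyclohexane-1-carboxylate, via Michael adduct 9 (not isolated)
Conditions: 3, LiN(i-Pr)2, THF, −78 °C; 8, −78 → −20 °C; then NaOMe, MeOH, 65 °C; 1 M HCl, 0 °C (to pH 4)
Reagents that add atoms: none
Why: Symmetric 3 gives a single lithium enolate, which adds 1,4 to the doubly activated alkene of 8 at the future C6 (Michael addition of a ketone enolate to an alkylidene malonate, a well-documented pairing) to give the malonate enolate of 9. In NaOMe/MeOH this anion equilibrates with the C3 ketone enolate, which attacks one malonate ester carbonyl (Dieckmann condensation); the sequence is the long-established Michael–Dieckmann annulation to 2,4-dioxocyclohexanecarboxylates. The ring closes in the 6-(enolendo)-exo-trig mode, which is favoured, whereas the C5 enolate or the malonate carbon could only form four-membered rings, so one ring size is possible. Loss of methoxide and deprotonation at C3 give the cyclic 1,3-diketonate, a thermodynamic sink that also drains the reversible Michael and retro-Michael equilibria and reopens any enol lactone formed by O-acylation. Four stereocentres (C1, C3, C5, C6) form without control, and none is needed, since all are erased in step 6. The selectivity required is conjugate addition over proton transfer from the γ-CH2 of 8; it rests on the low temperature, the unhindered β-carbon and the strong activation by two esters. After this step all six carbons of ring A and all six substituents are in place.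

Step 6
Reactants: 10 methyl 3,5-bis(3-methylbut-2-en-1-yl)-2,4-dioxo-6-{2-[4-(prop-2-en-1-yloxy)phenyl]ethyl}cyclohexane-1-carboxylate
Product: 12 methyl 2,4-dihydroxy-3,5-bis(3-methylbut-2-en-1-yl)-6-{2-[4-(prop-2-en-1-yloxy)phenyl]ethyl}benzoate, via selenide 11 (not isolated)
Conditions: LiN(i-Pr)2 (2.2 equiv), THF, −78 → −20 °C; PhSeBr (1.0 equiv), −78 °C; AcOH; then 30% H2O2, pyridine, CH2Cl2, 0 °C → rt
Reagents that add atoms: none
Why: The first equivalent of base gives the C2–C3–C4 diketonate and the second removes C1–H; the dianion should react with PhSeBr at its more basic terminus C1, anti to the pseudoaxial C6 side chain, which places selenium syn to C6–H. Oxidation to the selenoxide and syn-elimination (selenoxide dehydrogenation of a β-dicarbonyl compound) give the C1=C6 alkene, and enolisation of C4 towards C5 gives the arene below room temperature in a pyridine buffer, with no acid, halonium or quinone present to cyclise the new o-prenylphenols.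

Step 7
Reactants: 12 methyl 2,4-dihydroxy-3,5-bis(3-methylbut-2-en-1-yl)-6-{2-[4-(prop-2-en-1-yloxy)phenyl]ethyl}benzoate
Product: 13 methyl 2,4-dihydroxy-6-[2-(4-hydroxyphenyl)ethyl]-3,5-bis(3-methylbut-2-en-1-yl)benzoate
Conditions: Pd(PPh3)4 (5 mol %), morpholine, THF, rt
Reagents that add atoms: none
Why: Tsuji–Trost deallylation: zerovalent palladium ionises the aryl allyl ether to a π-allyl complex that morpholine traps; the prenyl groups carry no leaving group and the hindered methyl ester is inert to the amine at room temperature.

## Compound list

1 | 6-methylhept-5-en-2-one | CC(C)=CCCC(C)=O | starting material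
2 | 1-bromo-3-methylbut-2-ene | CC(C)=CCBr | starting material
3 | 2,10-dimethylundeca-2,9-dien-6-one | CC(C)=CCCC(=O)CCC=C(C)C | intermediate
4 | 3-(4-hydroxyphenyl)propan-1-ol | OCCCc1ccc(O)cc1 | starting material
5 | 3-[4-(prop-2-en-1-yloxy)phenyl]propan-1-ol | OCCCc1ccc(OCC=C)cc1 | intermediate
6 | 3-[4-(prop-2-en-1-yloxy)phenyl]propanal | O=CCCc1ccc(OCC=C)cc1 | intermediate
7 | dimethyl propanedioate | COC(=O)CC(=O)OC | starting material
8 | dimethyl 2-{3-[4-(prop-2-en-1-yloxy)phenyl]propylidene}propanedioate | COC(=O)C(=CCCc1ccc(OCC=C)cc1)C(=O)OC | intermediate
9 | dimethyl 2-{9-methyl-4-(3-methylbut-2-en-1-yl)-5-oxo-1-[4-(prop-2-en-1-yloxy)phenyl]dec-8-en-3-yl}propanedioate (mixture of diastereomers) | COC(=O)C(C(=O)OC)C(CCc1ccc(OCC=C)cc1)C(CC=C(C)C)C(=O)CCC=C(C)C | intermediate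
10 | methyl 3,5-bis(3-methylbut-2-en-1-yl)-2,4-dioxo-6-{2-[4-(prop-2-en-1-yloxy)phenyl]ethyl}cyclohexane-1-carboxylate (mixture of diastereomers and enol tautomers) | COC(=O)C1C(=O)C(CC=C(C)C)C(=O)C(CC=C(C)C)C1CCc1ccc(OCC=C)cc1 | intermediate
11 | methyl 3,5-bis(3-methylbut-2-en-1-yl)-2,4-dioxo-1-(phenylselanyl)-6-{2-[4-(prop-2-en-1-yloxy)phenyl]ethyl}cyclohexane-1-carboxylate (selenium anti to the C6 side chain expected; mixture at C3 and C5) | COC(=O)C1([Se]c2ccccc2)C(=O)C(CC=C(C)C)C(=O)C(CC=C(C)C)C1CCc1ccc(OCC=C)cc1 | intermediate
12 | methyl 2,4-dihydroxy-3,5-bis(3-methylbut-2-en-1-yl)-6-{2-[4-(prop-2-en-1-yloxy)phenyl]ethyl}benzoate | COC(=O)c1c(O)c(CC=C(C)C)c(O)c(CC=C(C)C)c1CCc1ccc(OCC=C)cc1 | intermediate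
13 | methyl 2,4-dihydroxy-6-[2-(4-hydroxyphenyl)ethyl]-3,5-bis(3-methylbut-2-en-1-yl)benzoate | COC(=O)c1c(O)c(CC=C(C)C)c(O)c(CC=C(C)C)c1CCc1ccc(O)cc1 | target

## Step count and risks

Total step count: 7. Longest linear sequence: 6 steps (steps 2 to 7); step 1 feeds the convergent key step.

**Step 5 (key step).**
- Most likely failure: proton transfer from the γ-CH2 of **8** to the lithium enolate, which deconjugates or oligomerises the acceptor instead of adding to it.
- Second failure: slow Dieckmann closure at the substituted C3, so that **9** fragments by retro-Michael reaction on heating.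
- Fallback: it sets out from **3** and **6**. A directed aldol addition (LiN(i-Pr)2, THF, −78 °C) should give the β-hydroxy ketone F1. Mesylation and elimination (MsCl, Et3N, then DBU) should give the enone F2. The soft anion of **7** (NaOMe, MeOH, reflux) should then add to F2, which has no acidic γ-position of the malonate type, and reach **9** from the other side. The fallback rejoins the route at **10**.

**Step 6.**
- Selenenylation may occur at C3 instead of C1.
- Selenium may be delivered syn to the C6 side chain, which leaves no syn hydrogen for elimination.
- Perseleninic acid formed from H2O2 may epoxidise the prenyl alkenes or oxidise the new phenols.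
- Fallback: it sets out from **10**. Silylation (Me3SiOTf, Et3N, CH2Cl2) should give the bis(trimethylsilyl) dienol ether F3, a cyclohexa-1,3-diene. DDQ with 2,4,6-collidine at 0 °C should dehydrogenate it to the bis-silylated arene F4; the phenols are masked, so DDQ cannot draw them into chromene formation. K2CO3 in MeOH should remove the silyl groups. The fallback rejoins the route at **12**.

**Step 4.**
- Self-aldol condensation of the enolisable aldehyde, deconjugation of **8** to its β,γ-isomer, and addition of a second malonate to **8** can all erode the condensation.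
- Fallback: it sets out from **5**. I2, PPh3 and imidazole should give the iodide F5. Alkylation of **7** (NaH, THF) should give the alkylmalonate F6. Selenenylation (NaH, PhSeBr) should give the selenide F7, whose selenoxide (H2O2, pyridine) can only eliminate into the side chain. The fallback rejoins the route at **8**.

**Step 1.**
- Equilibration of the kinetic enolate with product ketone would lead to alkylation at the internal α-carbon and to dialkylation.
- Fallback: it sets out from **1**. Carbomethoxylation at the methyl group (NaH, dimethyl carbonate) should give the β-keto ester F8. Alkylation at the doubly activated carbon (K2CO3, **2**, acetone) should give the C-prenylated β-keto ester F9. Krapcho dealkoxycarbonylation (LiCl, wet DMSO, 150 °C) then follows. The fallback rejoins the route at **3**.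

## Further compounds

F1 | step 5 | 5-{1-hydroxy-3-[4-(prop-2-en-1-yloxy)phenyl]propyl}-2,10-dimethylundeca-2,9-dien-6-one (mixture of diastereomers) | CC(C)=CCC(C(O)CCc1ccc(OCC=C)cc1)C(=O)CCC=C(C)C
F2 | step 5 | (E)-2,10-dimethyl-5-{3-[4-(prop-2-en-1-yloxy)phenyl]propylidene}undeca-2,9-dien-6-one | CC(C)=CC/C(=C\CCc1ccc(OCC=C)cc1)C(=O)CCC=C(C)C
F3 | step 6 | methyl 3,5-bis(3-methylbut-2-en-1-yl)-6-{2-[4-(prop-2-en-1-yloxy)phenyl]ethyl}-2,4-bis[(trimethylsilyl)oxy]cyclohexa-1,3-diene-1-carboxylate (mixture of diastereomers) | COC(=O)C1=C(O[Si](C)(C)C)C(CC=C(C)C)=C(O[Si](C)(C)C)C(CC=C(C)C)C1CCc1ccc(OCC=C)cc1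
F4 | step 6 | methyl 3,5-bis(3-methylbut-2-en-1-yl)-6-{2-[4-(prop-2-en-1-yloxy)phenyl]ethyl}-2,4-bis[(trimethylsilyl)oxy]benzoate | COC(=O)c1c(O[Si](C)(C)C)c(CC=C(C)C)c(O[Si](C)(C)C)c(CC=C(C)C)c1CCc1ccc(OCC=C)cc1
F5 | step 4 | 1-(3-iodopropyl)-4-(prop-2-en-1-yloxy)benzene | ICCCc1ccc(OCC=C)cc1
F6 | step 4 | dimethyl 2-{3-[4-(prop-2-en-1-yloxy)phenyl]propyl}propanedioate | COC(=O)C(CCCc1ccc(OCC=C)cc1)C(=O)OC
F7 | step 4 | dimethyl 2-(phenylselanyl)-2-{3-[4-(prop-2-en-1-yloxy)phenyl]propyl}propanedioate | COC(=O)C(CCCc1ccc(OCC=C)cc1)([Se]c1ccccc1)C(=O)OC
F8 | step 1 | methyl 7-methyl-3-oxooct-6-enoate | COC(=O)CC(=O)CCC=C(C)C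
F9 | step 1 | methyl 7-methyl-2-(3-methylbut-2-en-1-yl)-3-oxooct-6-enoate | COC(=O)C(CC=C(C)C)C(=O)CCC=C(C)C
A1 | alternative 1 | methyl 2,4-dihydroxy-6-[2-(4-hydroxyphenyl)ethyl]benzoate | COC(=O)c1c(O)cc(O)cc1CCc1ccc(O)cc1
A2 | alternative 2 | methyl 3-(3-methylbut-2-en-1-yl)-4-oxo-2-{2-[4-(prop-2-en-1-yloxy)phenyl]ethyl}cyclobut-2-ene-1-carboxylate | COC(=O)C1C(CCc2ccc(OCC=C)cc2)=C(CC=C(C)C)C1=O
A3 | alternative 2 | [(5-methylhex-4-en-1-yn-1-yl)oxy]tri(propan-2-yl)silane | CC(C)=CCC#CO[Si](C(C)C)(C(C)C)C(C)C
A4 | alternative 2 | methyl 2-hydroxy-3,5-bis(3-methylbut-2-en-1-yl)-6-{2-[4-(prop-2-en-1-yloxy)phenyl]ethyl}-4-{[tri(propan-2-yl)silyl]oxy}benzoate | COC(=O)c1c(O)c(CC=C(C)C)c(O[Si](C(C)C)(C(C)C)C(C)C)c(CC=C(C)C)c1CCc1ccc(OCC=C)cc1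
A5 | alternative 3 | dimethyl 2-{1-chloro-3-[4-(prop-2-en-1-yloxy)phenyl]propylidene}propanedioate | COC(=O)C(C(=O)OC)=C(Cl)CCc1ccc(OCC=C)cc1
A6 | alternative 3 | dimethyl 2-{9-methyl-4-(3-methylbut-2-en-1-yl)-5-oxo-1-[4-(prop-2-en-1-yloxy)phenyl]dec-8-en-3-ylidene}propanedioate | COC(=O)C(C(=O)OC)=C(CCc1ccc(OCC=C)cc1)C(CC=C(C)C)C(=O)CCC=C(C)C
A7 | alternative 3 | methyl 5-(3-methylbut-2-en-1-yl)-6-(4-methylpent-3-en-1-yl)-2-oxo-4-{2-[4-(prop-2-en-1-yloxy)phenyl]ethyl}-2H-pyran-3-carboxylate | COC(=O)C1=C(CCc2ccc(OCC=C)cc2)C(CC=C(C)C)=C(CCC=C(C)C)OC1=O
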